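Assumption: positions are labelled with germacrane numbering (ring C1–C10, lactone unit C11–C13, ester carbon C14, methyl C15, side-chain carbons primed), and every compound marked "starting material" is taken as purchasable.

## Retrosynthetic overview

1. Target 34 ⇐ outer-face epoxidation of 4,5-alkene 33 ⇐ HCl opening of the side-chain oxirane of 32 ⇐ acylation of the C8 hydroxyl of macrocycle 26 with (2R,3R)-epoxyangelic acid 30.
2. Ten-membered ring (formed second) ⇐ ring-closing metathesis at C1=C10 of acrylate 24; the acrylate unit and C9 come from the proposed nickel/chromium coupling of methyl 2-bromoacrylate with aldehyde 20.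
3. α-Methylene lactone (formed first) ⇐ palladium-catalysed carbonylative lactonisation of the 2-bromoallyl/C6-hydroxyl unit of 16.
4. C6–C7–C8 syn,syn triad ⇐ Evans aldol (C7, C8), alkenyl Grignard on a Weinreb amide (C5–C6 bond), Narasaka–Prasad reduction (C6); a PMB-to-acetal switch tells O8 from O6.
5. Ring order: lactone, then carbocycle, then the 4,5-oxirane last.

## Route

Step 1
Reactants: 1 3-bromobut-3-en-1-ol
Product: 2 3-bromobut-3-enoic acid
Conditions: TEMPO (20 mol %), PhI(OAc)2 (2.2 equiv), MeCN/H2O 1:1, 0 °C → rt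
Reagents that add atoms: water, O
Why: Oxoammonium (TEMPO/hypervalent iodine) oxidation takes the primary alcohol through the aldehyde hydrate to the acid under near-neutral conditions, so the vinyl bromide stays and the alkene does not move into conjugation.

Step 2
Reactants: 2 3-bromobut-3-enoic acid; 3 (R)-4-benzyloxazolidin-2-one
Product: 5 (R)-4-benzyl-3-(3-bromobut-3-enoyl)oxazolidin-2-one, via mixed pivalic anhydride 4 (not isolated)
Conditions: t-BuCOCl, Et3N, THF, −20 °C; then 3, LiCl, −20 °C → rt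
Reagents that add atoms: none
Why: LiCl-promoted N-acylation through the mixed anhydride needs no strong base, which keeps the β,γ-unsaturated acyl group unconjugated.

Step 3
Reactants: 5 (R)-4-benzyl-3-(3-bromobut-3-enoyl)oxazolidin-2-one; 6 2-[(4-methoxybenzyl)oxy]acetaldehyde
Product: 8 (R)-4-benzyl-3-[(2R,3R)-2-(1-bromoethenyl)-3-hydroxy-4-[(4-methoxybenzyl)oxy]butanoyl]oxazolidin-2-one, via Z boron enolate 7 (not isolated)
Conditions: Bu2BOTf, i-Pr2NEt, CH2Cl2, −78 → 0 °C; 6, −78 → 0 °C; pH 7 buffer, MeOH, H2O2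
Reagents that add atoms: none
Why: Evans syn-aldol reaction: the Z boron enolate reacts through a Zimmerman–Traxler chair on the face away from the benzyl group of the (R)-auxiliary, which sets C7 and C8 (7,8-syn).

Step 4
Reactants: 8 aldol adduct
Product: 9 (2R,3R)-2-(1-bromoethenyl)-3-hydroxy-N-methoxy-4-[(4-methoxybenzyl)oxy]-N-methylbutanamide
Conditions: AlMe3, MeNHOMe·HCl, CH2Cl2, −20 → 0 °C
Reagents that add atoms: N,O-dimethylhydroxylamine hydrochloride, CNOC.Cl
Why: Aluminium-amide transamination to the Weinreb amide, helped by the free β-hydroxyl, removes the auxiliary without touching C7 or C8.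

Step 5
Reactants: 10 hex-5-en-1-yne
Product: 12 (E)-1-iodo-2-methylhexa-1,5-diene, via alkenyldimethylalane 11 (not isolated)
Conditions: AlMe3 (2 equiv), Cp2ZrCl2 (25 mol %), CH2Cl2, 0 °C → rt; then I2, THF, −30 → 0 °C
Reagents that add atoms: trimethylaluminium, C[Al](C)C; iodine, [I][I]
Why: Negishi zirconium-catalysed carboalumination adds methyl and aluminium syn across the terminal alkyne (methyl on the inner carbon), and iodinolysis with retention fixes the E geometry of the later C4=C5 bond; the isolated alkene is much slower.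

Step 6
Reactants: 9 Weinreb amide; 12 (E)-1-iodo-2-methylhexa-1,5-diene
Product: 14 (2R,3R,5E)-3-(1-bromoethenyl)-2-hydroxy-1-[(4-methoxybenzyl)oxy]-6-methyldeca-5,9-dien-4-one, via alkenylmagnesium chloride 13 (not isolated)
Conditions: 12, i-PrMgCl·LiCl, THF, 0 °C → rt; 9 + i-PrMgCl (1 equiv), THF, −20 °C, then 13 (2 equiv), −20 → 0 °C; aq. NH4Cl
Reagents that add atoms: none
Why: Iodine–magnesium exchange keeps the E geometry, the Grignard reagent stops at the ketone through the chelated tetrahedral intermediate of the Weinreb amide, and a Grignard reagent does not exchange with the vinyl bromide.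

Step 7
Reactants: 14 β-hydroxy enone
Product: 15 (2R,3S,4R,5E)-3-(1-bromoethenyl)-1-[(4-methoxybenzyl)oxy]-6-methyldeca-5,9-diene-2,4-diol
Conditions: Et2BOMe, THF/MeOH 4:1, −78 °C; NaBH4; AcOH, MeOH co-evaporation
Reagents that add atoms: none
Why: Narasaka–Prasad reduction: external hydride attacks the six-membered diethylboron chelate axially and gives the 1,3-syn diol, which sets C6 syn to O8 (and to the C7 branch).

Step 8
Reactants: 15 syn-diol
Product: 16 (1R,2E)-1-[(1S)-2-bromo-1-[(4R)-2-(4-methoxyphenyl)-1,3-dioxolan-4-yl]prop-2-en-1-yl]-3-methylhepta-2,6-dien-1-ol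
Conditions: DDQ (1.2 equiv), 4 Å molecular sieves, CH2Cl2, −10 °C
Reagents that add atoms: none
Why: Oikawa–Yonemitsu oxidative acetalisation: the oxocarbenium ion made from the PMB ether can only be trapped by the neighbouring C8 hydroxyl in a five-membered ring, so O8 is masked and O6 stays free (the acetal carbon forms as an epimer mixture that is removed in step 10).

Step 9
Reactants: 16 hydroxy acetal
Product: 17 (4S,5R)-4-[(4R)-2-(4-methoxyphenyl)-1,3-dioxolan-4-yl]-5-[(1E)-2-methylhexa-1,5-dien-1-yl]-3-methylideneoxolan-2-one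
Conditions: Pd(PPh3)4 (5 mol %), CO (1 atm), Et3N, MeCN, 65 °C
Reagents that add atoms: carbon monoxide, [C-]#[O+]
Why: Carbonylative lactonisation: the vinyl bromide adds to zerovalent palladium, CO inserts, and the only free hydroxyl (C6) captures the acylpalladium to give the α-methylene-γ-butyrolactone with C6 and C7 unchanged (trans).

Step 10
Reactants: 17 lactone acetal
Product: 18 (4R,5R)-4-[(1R)-1,2-dihydroxyethyl]-5-[(1E)-2-methylhexa-1,5-dien-1-yl]-3-methylideneoxolan-2-one
Conditions: AcOH/THF/H2O 3:1:1, 35 °C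
Reagents that add atoms: none
Why: Mild acid hydrolysis of the arylidene acetal frees the C8/C9 diol and is too weak to open or move the lactone.

Step 11
Reactants: 18 diol
Product: 19 (4S,5R)-4-[(1R)-1,2-bis(triethylsilyloxy)ethyl]-5-[(1E)-2-methylhexa-1,5-dien-1-yl]-3-methylideneoxolan-2-one
Conditions: Et3SiOTf (2.5 equiv), 2,6-lutidine, CH2Cl2, −78 °C
Reagents that add atoms: triethylsilyl trifluoromethanesulfonate, CC[Si](CC)(CC)OS(=O)(=O)C(F)(F)F
Why: Exhaustive silylation with the triflate prepares the selective oxidation of the primary silyl ether.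

Step 12
Reactants: 19 bis(triethylsilyl) ether
Product: 20 (2R)-2-[(2R,3S)-2-[(1E)-2-methylhexa-1,5-dien-1-yl]-4-methylidene-5-oxooxolan-3-yl]-2-(triethylsilyloxy)acetaldehyde
Conditions: (COCl)2, DMSO, CH2Cl2, −78 → −30 °C; Et3N, −78 °C → rt
Reagents that add atoms: none
Why: Under Swern conditions the chlorosulfonium salt cleaves and oxidises a primary triethylsilyl ether far faster than a secondary one, so the C9 aldehyde forms directly with O8 still protected and C8 not epimerised.

Step 13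
Reactants: 20 α-silyloxy aldehyde; 21 methyl 2-bromoprop-2-enoate
Product: 23 methyl (3S,4R)-3-hydroxy-4-[(2R,3S)-2-[(1E)-2-methylhexa-1,5-dien-1-yl]-4-methylidene-5-oxooxolan-3-yl]-2-methylidene-4-(triethylsilyloxy)butanoate, via chromium allenolate 22 (not isolated)
Conditions: CrCl2 (6 equiv), NiCl2 (2 mol %), DMF/THF 1:2, 0 °C → rt; 21 (3 equiv) by syringe pump
Reagents that add atoms: none
Why: Proposed new method: a nickel/chromium-mediated carbonyl addition that uses a 2-haloacrylate as the alkenyl donor and forms the C9–C10 bond; zerovalent nickel inserts into the C(sp2)–Br bond of 21, transmetalation to trivalent chromium gives 22 (a C-bound vinylchromium that is also an O-bound allenolate), this adds only to the aldehyde (esters and the methylene lactone are inert to organochromium reagents), and a polar Felkin–Anh transition state with the C8–OSiEt3 bond anti to the incoming carbon sets C9 as the 8,9-anti isomer; the closest known reactions are the Nozaki–Hiyama–Kishi alkenylation of aldehydes with haloalkenes and the chromium Reformatsky reaction of α-bromo esters, neither shown for 2-haloacrylates.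

Step 14
Reactants: 23 allylic alcohol
Product: 24 methyl (3S,4R)-3-acetoxy-4-[(2R,3S)-2-[(1E)-2-methylhexa-1,5-dien-1-yl]-4-methylidene-5-oxooxolan-3-yl]-2-methylidene-4-(triethylsilyloxy)butanoate
Conditions: Ac2O, pyridine, DMAP (cat.), CH2Cl2, 0 °C
Reagents that add atoms: acetic anhydride, CC(=O)OC(C)=O
Why: Standard acylation installs the C9 acetate of the target and removes the free allylic alcohol before metathesis.

Step 15
Reactants: 24 diene acetate
Product: 25 methyl (1(10)E,4E,6R,7S,8R,9S)-9-acetoxy-8-(triethylsilyloxy)germacra-1(10),4,11(13)-trien-12,6-olid-14-oate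
Conditions: second-generation Hoveyda–Grubbs catalyst (15 mol %, two portions), toluene (1 mM), 90 °C
Reagents that add atoms: none
Why: Ring-closing metathesis: the ruthenium alkylidene loads on the monosubstituted C1 alkene and closes onto the acrylate to give the ten-membered ring with C9 and C2 cis (the conjugated E enoate), while closure onto the lactone methylene would need an eight-membered ring holding a trans alkene.

Step 16
Reactants: 25 macrocyclic silyl ether
Product: 26 methyl (1(10)E,4E,6R,7R,8R,9S)-9-acetoxy-8-hydroxygermacra-1(10),4,11(13)-trien-12,6-olid-14-oate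
Conditions: HF·pyridine, pyridine, THF, 0 °C
Reagents that add atoms: none
Why: Buffered fluoride cleaves the secondary triethylsilyl ether under mildly acidic conditions where acetyl migration from O9 to O8 is slow.

Step 17
Reactants: 27 angelic acid ((Z)-2-methylbut-2-enoic acid)
Product: 28 (Z)-2-methylbut-2-en-1-ol
Conditions: LiAlH4, Et2O, 0 °C → rt
Reagents that add atoms: none
Why: Hydride reduction of the acid gives the allylic alcohol without Z/E isomerisation.

Step 18
Reactants: 28 (Z)-2-methylbut-2-en-1-ol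
Product: 29 [(2S,3R)-2,3-dimethyloxiran-2-yl]methanol
Conditions: Ti(OiPr)4 (10 mol %), L-(+)-diethyl tartrate (12 mol %), t-BuOOH, 4 Å molecular sieves, CH2Cl2, −20 °C
Reagents that add atoms: tert-butyl hydroperoxide, CC(C)(C)OO
Why: Sharpless asymmetric epoxidation: L-(+)-tartrate delivers oxygen to the same enantioface as in geraniol → (2S,3S)-epoxygeraniol, which here sets C2′ and C3′ as (2S,3R).

Step 19
Reactants: 29 epoxy alcohol
Product: 30 (2R,3R)-2,3-dimethyloxirane-2-carboxylic acid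
Conditions: TEMPO (20 mol %), PhI(OAc)2 (2.2 equiv), MeCN/H2O 1:1, rt
Reagents that add atoms: water, O
Why: The same oxoammonium oxidation as in step 1 reaches the acid under neutral conditions that keep the oxirane closed.

Step 20
Reactants: 26 macrocyclic alcohol; 30 (2R,3R)-2,3-dimethyloxirane-2-carboxylic acid
Product: 32 methyl (1(10)E,4E,6R,7S,8R,9S)-9-acetoxy-8-{[(2R,3R)-2,3-dimethyloxirane-2-carbonyl]oxy}germacra-1(10),4,11(13)-trien-12,6-olid-14-oate, via Yamaguchi mixed anhydride 31 (not isolated)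
Conditions: 30, 2,4,6-trichlorobenzoyl chloride, Et3N, toluene, rt; then 26, DMAP, toluene, rt → 40 °C
Reagents that add atoms: none
Why: Yamaguchi esterification: DMAP passes the compact oxirane acyl group from the preformed mixed anhydride to the hindered C8 hydroxyl faster than the neighbouring acetate can migrate.

Step 21
Reactants: 32 epoxyangelate ester
Product: 33 methyl (1(10)E,4E,6R,7S,8R,9S)-9-acetoxy-8-{[(2S,3S)-3-chloro-2-hydroxy-2-methylbutanoyl]oxy}germacra-1(10),4,11(13)-trien-12,6-olid-14-oate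
Conditions: HCl (1 M in Et2O, 3 equiv), CH2Cl2, −30 → 0 °C
Reagents that add atoms: hydrogen chloride, Cl
Why: Acid-mediated epoxide opening: chloride attacks the protonated glycidic ester at C3′ (away from the acyl-bearing quaternary carbon) by SN2 with inversion, giving the (2S,3S)-chlorohydrin before any ring oxirane is present.

Step 22
Reactants: 33 chlorohydrin 4,5-alkene
Product: 34 methyl (1(10)E,4R,5R,6S,7R,8R,9S)-9-acetoxy-8-{[(2S,3S)-3-chloro-2-hydroxy-2-methylbutanoyl]oxy}-4,5-epoxygermacra-1(10),11(13)-dien-12,6-olid-14-oate (target)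
Conditions: mCPBA (1.3 equiv), NaHCO3, CH2Cl2, 0 °C
Reagents that add atoms: 3-chloroperoxybenzoic acid, O=C(OO)c1cccc(Cl)c1
Why: Prilezhaev epoxidation: C4=C5 is the only electron-rich alkene, allylic 1,3-strain with the C4 methyl keeps H6 in the alkene plane so that C7 covers the inner face, and attack on the outer face gives the (4R,5R)-oxirane syn to the C6 oxygen.

## Compound list

1 | 3-bromobut-3-en-1-ol | C=C(Br)CCO | starting material
2 | 3-bromobut-3-enoic acid | C=C(Br)CC(=O)O | intermediate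
3 | (R)-4-benzyloxazolidin-2-one | O=C1N[C@H](Cc2ccccc2)CO1 | starting material
4 | 3-bromobut-3-enoic pivalic anhydride | C=C(Br)CC(=O)OC(=O)C(C)(C)C | intermediate (not isolated)
5 | (R)-4-benzyl-3-(3-bromobut-3-enoyl)oxazolidin-2-one | C=C(Br)CC(=O)N1[C@H](Cc2ccccc2)COC1=O | intermediate
6 | 2-[(4-methoxybenzyl)oxy]acetaldehyde | O=CCOCc1ccc(OC)cc1 | starting material
7 | dibutylboron (Z)-enolate of imide 5 | CCCCB(CCCC)O/C(=C\C(Br)=C)N1[C@H](Cc2ccccc2)COC1=O | intermediate (not isolated)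
8 | (R)-4-benzyl-3-[(2R,3R)-2-(1-bromoethenyl)-3-hydroxy-4-[(4-methoxybenzyl)oxy]butanoyl]oxazolidin-2-one | O=C([C@H](C(Br)=C)[C@@H](O)COCc1ccc(OC)cc1)N1[C@H](Cc2ccccc2)COC1=O | intermediate
9 | (2R,3R)-2-(1-bromoethenyl)-3-hydroxy-N-methoxy-4-[(4-methoxybenzyl)oxy]-N-methylbutanamide | CON(C)C(=O)[C@H](C(Br)=C)[C@@H](O)COCc1ccc(OC)cc1 | intermediate
10 | hex-5-en-1-yne | C#CCCC=C | starting material
11 | dimethyl[(E)-2-methylhexa-1,5-dien-1-yl]alane | C[Al](C)/C=C(\C)CCC=C | intermediate (not isolated)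
12 | (E)-1-iodo-2-methylhexa-1,5-diene | I/C=C(\C)CCC=C | intermediate
13 | chloro[(E)-2-methylhexa-1,5-dien-1-yl]magnesium | Cl[Mg]/C=C(\C)CCC=C | intermediate (not isolated)
14 | (2R,3R,5E)-3-(1-bromoethenyl)-2-hydroxy-1-[(4-methoxybenzyl)oxy]-6-methyldeca-5,9-dien-4-one | C=CCC/C(C)=C/C(=O)[C@H](C(Br)=C)[C@@H](O)COCc1ccc(OC)cc1 | intermediate
15 | (2R,3S,4R,5E)-3-(1-bromoethenyl)-1-[(4-methoxybenzyl)oxy]-6-methyldeca-5,9-diene-2,4-diol | C=CCC/C(C)=C/[C@@H](O)[C@H](C(Br)=C)[C@@H](O)COCc1ccc(OC)cc1 | intermediate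
16 | (1R,2E)-1-[(1S)-2-bromo-1-[(4R)-2-(4-methoxyphenyl)-1,3-dioxolan-4-yl]prop-2-en-1-yl]-3-methylhepta-2,6-dien-1-ol (acetal carbon as epimer mixture) | C=CCC/C(C)=C/[C@@H](O)[C@H](C(Br)=C)[C@@H]1COC(c2ccc(OC)cc2)O1 | intermediate
17 | (4S,5R)-4-[(4R)-2-(4-methoxyphenyl)-1,3-dioxolan-4-yl]-5-[(1E)-2-methylhexa-1,5-dien-1-yl]-3-methylideneoxolan-2-one | C=C1C(=O)O[C@H](/C=C(\C)CCC=C)[C@H]1[C@@H]1COC(c2ccc(OC)cc2)O1 | intermediate
18 | (4R,5R)-4-[(1R)-1,2-dihydroxyethyl]-5-[(1E)-2-methylhexa-1,5-dien-1-yl]-3-methylideneoxolan-2-one | C=C1C(=O)O[C@H](/C=C(\C)CCC=C)[C@H]1[C@@H](O)CO | intermediate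
19 | (4S,5R)-4-[(1R)-1,2-bis(triethylsilyloxy)ethyl]-5-[(1E)-2-methylhexa-1,5-dien-1-yl]-3-methylideneoxolan-2-one | C=C1C(=O)O[C@H](/C=C(\C)CCC=C)[C@H]1[C@@H](O[Si](CC)(CC)CC)CO[Si](CC)(CC)CC | intermediate
20 | (2R)-2-[(2R,3S)-2-[(1E)-2-methylhexa-1,5-dien-1-yl]-4-methylidene-5-oxooxolan-3-yl]-2-(triethylsilyloxy)acetaldehyde | C=C1C(=O)O[C@H](/C=C(\C)CCC=C)[C@H]1[C@@H](O[Si](CC)(CC)CC)C=O | intermediate
21 | methyl 2-bromoprop-2-enoate | C=C(Br)C(=O)OC | starting material
22 | methyl 2-(dichlorochromio)prop-2-enoate (chromium allenolate, C-bound form) | C=C([Cr](Cl)Cl)C(=O)OC | intermediate (not isolated)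
23 | methyl (3S,4R)-3-hydroxy-4-[(2R,3S)-2-[(1E)-2-methylhexa-1,5-dien-1-yl]-4-methylidene-5-oxooxolan-3-yl]-2-methylidene-4-(triethylsilyloxy)butanoate | C=C1C(=O)O[C@H](/C=C(\C)CCC=C)[C@H]1[C@@H](O[Si](CC)(CC)CC)[C@@H](O)C(=C)C(=O)OC | intermediate
24 | methyl (3S,4R)-3-acetoxy-4-[(2R,3S)-2-[(1E)-2-methylhexa-1,5-dien-1-yl]-4-methylidene-5-oxooxolan-3-yl]-2-methylidene-4-(triethylsilyloxy)butanoate | C=C1C(=O)O[C@H](/C=C(\C)CCC=C)[C@H]1[C@@H](O[Si](CC)(CC)CC)[C@@H](OC(C)=O)C(=C)C(=O)OC | intermediate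
25 | methyl (1(10)E,4E,6R,7S,8R,9S)-9-acetoxy-8-(triethylsilyloxy)germacra-1(10),4,11(13)-trien-12,6-olid-14-oate | C=C1C(=O)O[C@H](/C=C(\C)C2)[C@H]1[C@@H](O[Si](CC)(CC)CC)[C@@H](OC(C)=O)/C(C(=O)OC)=C\C2 | intermediate
26 | methyl (1(10)E,4E,6R,7R,8R,9S)-9-acetoxy-8-hydroxygermacra-1(10),4,11(13)-trien-12,6-olid-14-oate | C=C1C(=O)O[C@H](/C=C(\C)C2)[C@H]1[C@@H](O)[C@@H](OC(C)=O)/C(C(=O)OC)=C\C2 | intermediate
27 | angelic acid, (Z)-2-methylbut-2-enoic acid | C/C=C(/C)C(=O)O | starting material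
28 | (Z)-2-methylbut-2-en-1-ol | C/C=C(/C)CO | intermediate
29 | [(2S,3R)-2,3-dimethyloxiran-2-yl]methanol | OC[C@]1(C)O[C@@H]1C | intermediate
30 | (2R,3R)-2,3-dimethyloxirane-2-carboxylic acid | OC(=O)[C@]1(C)O[C@@H]1C | intermediate
31 | (2R,3R)-2,3-dimethyloxirane-2-carboxylic 2,4,6-trichlorobenzoic anhydride | O=C(OC(=O)[C@]1(C)O[C@@H]1C)c1c(Cl)cc(Cl)cc1Cl | intermediate (not isolated)
32 | methyl (1(10)E,4E,6R,7S,8R,9S)-9-acetoxy-8-{[(2R,3R)-2,3-dimethyloxirane-2-carbonyl]oxy}germacra-1(10),4,11(13)-trien-12,6-olid-14-oate | C=C1C(=O)O[C@H](/C=C(\C)C2)[C@H]1[C@@H](OC(=O)[C@]3(C)O[C@@H]3C)[C@@H](OC(C)=O)/C(C(=O)OC)=C\C2 | intermediate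
33 | methyl (1(10)E,4E,6R,7S,8R,9S)-9-acetoxy-8-{[(2S,3S)-3-chloro-2-hydroxy-2-methylbutanoyl]oxy}germacra-1(10),4,11(13)-trien-12,6-olid-14-oate | C=C1C(=O)O[C@H](/C=C(\C)C2)[C@H]1[C@@H](OC(=O)[C@](C)(O)[C@H](C)Cl)[C@@H](OC(C)=O)/C(C(=O)OC)=C\C2 | intermediate
34 | methyl (1(10)E,4R,5R,6S,7R,8R,9S)-9-acetoxy-8-{[(2S,3S)-3-chloro-2-hydroxy-2-methylbutanoyl]oxy}-4,5-epoxygermacra-1(10),11(13)-dien-12,6-olid-14-oate | C=C1C(=O)O[C@H]2[C@H]1[C@@H](OC(=O)[C@](C)(O)[C@H](C)Cl)[C@@H](OC(C)=O)/C(C(=O)OC)=C\CC[C@@]1(C)O[C@H]21 | target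

## Step count and risks

Total step count: 22. Longest linear sequence: 18 steps (1–4, 6–16, 20–22).

Three steps most likely to fail:

Step 15, ring-closing metathesis onto the hindered, electron-poor acrylate. It may stall or give oligomers. The fallback sets out from aldehyde 20 and comes back at 26, and it takes the ester out of the metathesis. Nickel/chromium coupling of 20 with commercial (2-bromoallyloxy)(tert-butyl)dimethylsilane (CrCl2, NiCl2 cat., DMF) gives the Felkin allylic alcohol F2. Ac2O/pyridine gives the acetate F3. Ring-closing metathesis of the now electron-rich 1,1-disubstituted alkene (second-generation Hoveyda–Grubbs catalyst, toluene, 80 °C) gives the macrocyclic bis-silyl ether F4. HF·pyridine removes both silyl groups to give the diol F5. MnO2 oxidises only the primary allylic alcohol to the enal F6. NaClO2/NaH2PO4/2-methyl-2-butene gives the acid F7, and MeI/KHCO3 in DMF gives 26.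

Step 13, the proposed nickel/chromium coupling of the 2-bromoacrylate. The bromoacrylate may homocouple or polymerise faster than it adds. The fallback uses known chemistry, sets out from aldehyde 20 and comes back at 23. Hydroalumination of methyl propiolate with i-Bu2AlH and N-methylmorpholine N-oxide in THF at 0 °C gives the vinylalane F1, which adds to 20 (0 °C → rt) with the same Felkin–Anh sense to give 23 (the vinylalumination route to Baylis–Hillman-type alcohols).

Step 21, the late HCl opening of the side-chain oxirane next to the 4,5-alkene and the methylene lactone. The fallback sets out from acid 30 and alcohol 26 and comes back at 33; the oxirane is opened before the coupling. Acid 30 with HCl in Et2O at 0 °C gives the chlorohydrin acid F8. 2,4,6-Trichlorobenzoyl chloride/Et3N turns it into the mixed anhydride F9, which acylates 26 (DMAP, toluene, 40 °C) to give 33 directly.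

## Further compounds

F1 | step 13 | methyl 2-(diisobutylalumanyl)prop-2-enoate | C=C(C(=O)OC)[Al](CC(C)C)CC(C)C
F2 | step 15 | (4S,5R)-4-[(1R,2S)-3-[(tert-butyldimethylsilyloxy)methyl]-2-hydroxy-1-(triethylsilyloxy)but-3-en-1-yl]-5-[(1E)-2-methylhexa-1,5-dien-1-yl]-3-methylideneoxolan-2-one | C=C1C(=O)O[C@H](/C=C(\C)CCC=C)[C@H]1[C@@H](O[Si](CC)(CC)CC)[C@@H](O)C(=C)CO[Si](C)(C)C(C)(C)C
F3 | step 15 | (4S,5R)-4-[(1R,2S)-2-acetoxy-3-[(tert-butyldimethylsilyloxy)methyl]-1-(triethylsilyloxy)but-3-en-1-yl]-5-[(1E)-2-methylhexa-1,5-dien-1-yl]-3-methylideneoxolan-2-one | C=C1C(=O)O[C@H](/C=C(\C)CCC=C)[C@H]1[C@@H](O[Si](CC)(CC)CC)[C@@H](OC(C)=O)C(=C)CO[Si](C)(C)C(C)(C)C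
F4 | step 15 | (1(10)Z,4E,6R,7S,8R,9S)-9-acetoxy-14-(tert-butyldimethylsilyloxy)-8-(triethylsilyloxy)germacra-1(10),4,11(13)-trien-12,6-olide | C=C1C(=O)O[C@H](/C=C(\C)C2)[C@H]1[C@@H](O[Si](CC)(CC)CC)[C@@H](OC(C)=O)/C(CO[Si](C)(C)C(C)(C)C)=C\C2
F5 | step 15 | (1(10)Z,4E,6R,7R,8R,9S)-9-acetoxy-8,14-dihydroxygermacra-1(10),4,11(13)-trien-12,6-olide | C=C1C(=O)O[C@H](/C=C(\C)C2)[C@H]1[C@@H](O)[C@@H](OC(C)=O)/C(CO)=C\C2
F6 | step 15 | (1(10)E,4E,6R,7R,8R,9S)-9-acetoxy-8-hydroxy-14-oxogermacra-1(10),4,11(13)-trien-12,6-olide | C=C1C(=O)O[C@H](/C=C(\C)C2)[C@H]1[C@@H](O)[C@@H](OC(C)=O)/C(C=O)=C\C2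
F7 | step 15 | (1(10)E,4E,6R,7R,8R,9S)-9-acetoxy-8-hydroxygermacra-1(10),4,11(13)-trien-12,6-olid-14-oic acid | C=C1C(=O)O[C@H](/C=C(\C)C2)[C@H]1[C@@H](O)[C@@H](OC(C)=O)/C(C(=O)O)=C\C2
F8 | step 21 | (2S,3S)-3-chloro-2-hydroxy-2-methylbutanoic acid | OC(=O)[C@](C)(O)[C@H](C)Cl
F9 | step 21 | (2S,3S)-3-chloro-2-hydroxy-2-methylbutanoic 2,4,6-trichlorobenzoic anhydride | O=C(OC(=O)[C@](C)(O)[C@H](C)Cl)c1c(Cl)cc(Cl)cc1Cl
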